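Time is what I trust in these flasks, so I count in fractions of the charge: how much starting material is left, and after how long.

| flask | starting material | second substrate | free catalyst | remark | time |
|---|---|---|---|---|---|
| north-west | 20 mM | 1 equiv | 1 mol% | run made earlier |  |
| west | 20 mM | 1 equiv | 1.4 mol% | run made earlier |  |
| north | 20 mM | 1 equiv | 2.2 mol% | run made earlier |  |
| south-west | 40 mM | 1 equiv | 1 mol% | run made earlier |  |
| grey | 20 mM (fed, over 1.50 d) | 1.00 equiv | 1 mol% | a stirred flask in which starting material is dosed at a steady rate over 1.50 d without added volume, worked up at 3.0 d | 3.0 d |
| teal | 20 mM | 1.00 equiv | 1 mol% | a single well-mixed tank run continuously and read at steady state, 3.0 d in it on average |  |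
| blue | 20 mM | 1.00 equiv | 1 mol% | plug flow through a tube for 3.0 d, no back-mixing | 3.0 d |
| violet | 20 mM | 1.00 equiv | 1 mol% | everything together in a closed stirred flask, run for 3.0 d | 3.0 d |

| run | time / d | target / % | isomer of the product / % | starting material / % |
|---|---|---|---|---|
| north-west | 0.250 | 4 | 0 | 100 |
| north-west | 0.833 | 8 | 2 | 90 |
| north-west | 1.25 | 10 | 9 | 84 |
| north-west | 2.00 | 11 | 16 | 74 |
| north-west | 3.00 | 10 | 32 | 58 |
| west | 0.500 | 6 | 1 | 91 |
| west | 1.04 | 11 | 8 | 79 |
| west | 1.25 | 15 | 14 | 77 |
| west | 2.08 | 13 | 29 | 57 |
| west | 2.50 | 12 | 40 | 47 |
| north | 0.208 | 5 | 0 | 96 |
| north | 0.333 | 8 | 3 | 92 |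
| north | 0.625 | 12 | 9 | 80 |
| north | 1.25 | 10 | 27 | 56 |
| north | 2.50 | 7 | 67 | 20 |
| south-west | 0.500 | 9 | 3 | 93 |
| south-west | 1.04 | 7 | 7 | 83 |
| south-west | 1.25 | 12 | 8 | 81 |
| south-west | 2.08 | 12 | 26 | 64 |
| south-west | 2.50 | 13 | 34 | 56 |

(standard deviation of a reading: 1.5 percentage points)

- the stated concentrations are those of everything mixed, before any reaction; amounts are the same in each set-up
- the numbers in the tables scatter by 1.5 percentage points (one standard deviation)
- the feed brings no volume worth counting
- the earlier runs were made in a closed, stirred flask

- the set-up with the highest share of target in all that became target or isomer of the product, at the outlet or at the end ("none" if the first two lie within 2 percentage points) (grey / teal / blue / violet / none)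
- share of target in all that became target or isomer of the product, at the outlet or at the end, grey
- share of target in all that became target or isomer of the product, at the outlet or at the end, teal
- share of target in all that became target or isomer of the product, at the outlet or at the end, blue
- share of target in all that became target or isomer of the product, at the outlet or at the end, violet

In the north-west run the fraction left falls almost in a straight line to 58 % at 3.00 d, an apparent zero order. The daily loss, the fraction of the charge that stops being starting material per day at 1 mol%, reads 0.140 d⁻¹. The share asked for is the target divided by target plus isomer; at 3.00 d in that run those two sum to 42.0 %, against 42.0 % gone from the starting material.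

The ladder starts with the target, whose last readings in that run average 10.3 %. The daily loss supplies that much in about 0.738 d, shorter than the dose of 1.50 d. Next come the dose, then the run of 3.0 d, and last the 7.14 d that the daily loss would need for a whole charge. In that run the isomer keeps growing while the target stays level, so the share falls as conversion rises.

My reckoning, for this charge at 1 mol%, is that conversion equals the daily loss times the mean age of the charge in the vessel. For violet and blue the age is 3.0 d, so conversion is 42.0 % and the share 24.5 %. Teal has the same mean age, so I give it the same conversion of 42.0 %, but I read no target level for a tank from the closed runs.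

In grey, 1.50 d remain after the dose, longer than the rise, so I keep the plateau. If each portion loses from its own entry, the age is 2.25 d and the share 32.7 %. If the loss runs flat from the start, grey equals violet. I expect grey between the two, and first.

The forecast says none, with grey 26 %, teal 20.5 %, blue 25 % and violet 25 %, on the ground that “target relaxes within about a day, so it ends near batch”. I differ on grey, whose midpoint of 28.7 % lies further above my violet than the forecast's 26 % lies above its 25 %, so I answer grey.

The best is grey: grey gives 29.7 %, blue and violet 25.4 %, teal 21.3 %.

    starting material + free catalyst ⇌ catalyst intermediate A (K = 72.0 M⁻¹, k = 0.0767 M⁻¹ s⁻¹)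
    target + free catalyst ⇌ isomer of the product + free catalyst, rate k2*[free catalyst]*[target] forward; the back reaction follows from the equilibrium constant (K = 19.0, k = 0.200 M⁻¹ s⁻¹)
    second substrate → decomposition product (k = 7.46 × 10⁻⁹ s⁻¹)
    catalyst intermediate B → free catalyst + second product (k = 7.93 × 10⁻⁴ s⁻¹)
    catalyst intermediate A → free catalyst + target (k = 7.40 × 10⁻⁴ s⁻¹)
    second substrate + free catalyst ⇌ catalyst intermediate B (K = 3500 M⁻¹, k = 0.107 M⁻¹ s⁻¹)

Grey ends with 11.4 % target, about blue's 11.2 %, on 38.5 % of the charge gone to target or isomer against blue's 44.1 %. Divided by the daily loss, grey's 38.5 % is an age of 2.75 d, above 2.25 d and below 3.0 d. In teal, 58.0 % of the charge stays as starting material; the daily loss over its average 3.0 d gives a conversion of 42.0 %, and its 8.89 % target over that gives a share of 21.2 %.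

(The earlier runs and the new flask come from a simulation with made-up constants, noise included.)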